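In ring A the fully substituted carbons C4 and C10 flank the ring-fusion CH at C5. This pattern is what a [4+2] union of a C3=C2–C1=C10 diene with a C4=C5 dienophile leaves behind, so both carbocycles are opened at once. A single intramolecular Diels–Alder reaction then makes C3–C4 and C5–C10, closes rings A and B, and sets C3, C4, C5 and C10. The substrate is an open chain with an (E)-2-methylenal at one end and a (1E,3E)-triethylsilyl dienol ether at the other. Its four-carbon tether holds the aldol-derived C8/C9 pair, which already carries the complete side chain. C3 emerges axial and is later reset through the ketone.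

Key step: step 15

Numbering: labdane numbering is used. C1–C10 form the decalin, C11–C16 the side chain, C17 is the exocyclic methylene, C18 the CH2OH on C4, and C19/C20 are the methyls on C4/C10. The target belongs to the ent-labdane series: trans-decalin, with O2, O3, C18 and C11 all equatorial.

Assumption: 4-ethoxy-4-oxobutylzinc bromide, the Ohira–Bestmann reagent, ethylene oxide solution and angelic acid are bought, and the 1E and 1Z dienol ethers of step 14 can be separated on amine-deactivated silica.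

Design notes:
- O15 and O16 are carried as TBDPS ethers and O18 later as a TBS ether, so that the two TES ethers (O3, O8) can be removed alone in step 18.
- The C13=C14 geometry requires syn hydrometalation of the butynediol ether. Anti hydroalumination would give the wrong isomer.
- Both aldehydes of the cycloaddition substrate are released in one oxidation, and the dienol ether is then made under kinetic conditions that pick out the doubly activated C2–H.

Step 1
Reactants: 1 2-butyne-1,4-diol
Product: 2 1,4-bis(tert-butyldiphenylsilyloxy)but-2-yne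
Conditions: TBDPSCl (2.2 equiv), imidazole, DMF, 0 °C to rt
Reagents that add atoms: tert-butyl(chloro)diphenylsilane, CC(C)(C)[Si](Cl)(c1ccccc1)c1ccccc1
Why: Imidazole-promoted silylation of two primary alcohols, with TBDPS chosen because it outlasts the later selective cleavage of TES ethers.

Step 2
Reactants: 2 1,4-bis(tert-butyldiphenylsilyloxy)but-2-yne
Product: 4 (E)-2-iodobut-2-ene-1,4-diol bis-TBDPS ether (CH2O groups cis), via vinylstannane 3 (not isolated)
Conditions: Bu3SnH, PdCl2(PPh3)2 (2 mol%), THF, 0 °C to rt; then I2, CH2Cl2, 0 °C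
Reagents that add atoms: iodine, [I][I]
Why: Palladium-catalysed hydrostannation adds H and Sn to the same face of the symmetrical alkyne (no regiochemical issue) and iododestannylation keeps the geometry, so the two CH2O groups end up cis as C13=C14 requires.

Step 3
Reactants: 4 (E)-vinyl iodide; 5 4-ethoxy-4-oxobutylzinc bromide
Product: 6 ethyl (Z)-7-(TBDPS-oxy)-5-(TBDPS-oxymethyl)hept-5-enoate
Conditions: PdCl2(dppf) (5 mol%), THF, rt to 45 °C
Reagents that add atoms: none
Why: Negishi sp2–sp3 cross-coupling proceeds with retention of alkene geometry, tolerates the ester, and brings in C12, C11, C9 and the future C10 carbonyl.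

Step 4
Reactants: 6 ethyl ester
Product: 7 (Z)-7-(TBDPS-oxy)-5-(TBDPS-oxymethyl)hept-5-enoic acid
Conditions: LiOH, THF/MeOH/H2O, rt; then 1 M HCl to pH 4
Reagents that add atoms: lithium hydroxide, [Li+].[OH-]
Why: Plain ester saponification, to which primary TBDPS ethers are inert at room temperature.

Step 5
Reactants: 7 side-chain acid; 8 (R)-4-benzyl-2-oxazolidinone
Product: 10 N-acyl oxazolidinone, via mixed pivalic anhydride 9 (not isolated)
Conditions: PivCl, Et3N, THF, −20 °C; then LiCl, 8, −20 °C to rt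
Reagents that add atoms: none
Why: N-acylation through a mixed anhydride (LiCl/Et3N variant), in which the auxiliary attacks the unhindered acyl carbon and strong base is avoided.

Step 6
Reactants: 11 4-pentenal
Product: 12 ethyl (E)-2-methylhepta-2,6-dienoate
Conditions: Ph3P=C(Me)CO2Et, CH2Cl2, rt
Reagents that add atoms: ethyl 2-(triphenylphosphoranylidene)propanoate, CCOC(=O)C(C)=P(c1ccccc1)(c1ccccc1)c1ccccc1
Why: Wittig olefination with a stabilised α-methyl ylide gives the E-trisubstituted enoate and thereby fixes the C4=C5 geometry that later decides the configuration at C4.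

Step 7
Reactants: 12 dienoate
Product: 13 ethyl (E)-2-methyl-6-oxohex-2-enoate
Conditions: OsO4 (2 mol%), NaIO4, 2,6-lutidine, dioxane/H2O, rt
Reagents that add atoms: osmium tetroxide, O=[Os](=O)(=O)=O; sodium periodate, [Na+].[O-]I(=O)(=O)=O
Why: In the Lemieux–Johnson cleavage, OsO4 dihydroxylates the electron-rich monosubstituted alkene much faster than the electron-poor trisubstituted enoate, and periodate cleaves the diol to the C8 aldehyde.

Step 8
Reactants: 10 N-acyl oxazolidinone; 13 enoate aldehyde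
Product: 15 syn-aldol imide (C9 R and C8 S), via dibutylboron Z-enolate 14 (not isolated)
Conditions: n-Bu2BOTf, Et3N, CH2Cl2, 0 °C; 13, −78 to 0 °C; then pH 7 buffer, MeOH, 30% H2O2, 0 °C
Reagents that add atoms: none
Why: In the Evans syn-aldol reaction the Z-boron enolate reacts through a Zimmerman–Traxler chair on the enolate face left open by the benzyl group, so the (R)-auxiliary sets C9 as R and C8 as S, a syn pair that becomes trans-diequatorial on ring B.

Step 9
Reactants: 15 syn-aldol imide
Product: 16 β-hydroxy Weinreb amide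
Conditions: MeNH(OMe)·HCl, AlMe3, THF, −15 to 0 °C
Reagents that add atoms: N,O-dimethylhydroxylamine hydrochloride, CNOC.Cl
Why: Aluminium-amide transamination is steered to the exocyclic imide carbonyl by the aluminium alkoxide of the free C8 hydroxyl and is fast enough at low temperature to leave the enoate untouched.

Step 10
Reactants: 16 β-hydroxy Weinreb amide
Product: 17 C8 triethylsilyl ether
Conditions: TESOTf, 2,6-lutidine, CH2Cl2, −78 to 0 °C
Reagents that add atoms: triethylsilyl trifluoromethanesulfonate, CC[Si](CC)(CC)OS(=O)(=O)C(F)(F)F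
Why: Silylation with a silyl triflate and a hindered base protects the secondary alcohol without retro-aldol cleavage.

Step 11
Reactants: 17 TES-protected Weinreb amide
Product: 19 terminal alkyne bearing the free C18 allylic alcohol, via hydroxy aldehyde 18 (not isolated)
Conditions: i-Bu2AlH (3.5 equiv), CH2Cl2, −78 °C; MeOH; then K2CO3, MeC(O)C(N2)P(O)(OMe)2, MeOH, 0 °C to rt
Reagents that add atoms: dimethyl (1-diazo-2-oxopropyl)phosphonate, CC(=O)C(=[N+]=[N-])P(=O)(OC)OC
Why: The hydride stops at the chelated hemiaminal of the Weinreb amide while taking the enoate to the allylic alcohol, and the aldehyde released by methanol undergoes Ohira–Bestmann (Seyferth–Gilbert) homologation in the same flask under carbonate conditions mild enough to preserve C9.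

Step 12
Reactants: 19 alkynol
Product: 22 diol with the (E)-C10=C1 alkene, via vinylalane 20 (not isolated), via lithium alanate 21 (not isolated)
Conditions: AlMe3 (4 equiv), Cp2ZrCl2 (25 mol%), CH2Cl2, 0 °C to rt; evaporate; n-BuLi, THF/hexane, −78 °C; ethylene oxide, −78 to 0 °C
Reagents that add atoms: trimethylaluminium, C[Al](C)C; ethylene oxide, C1CO1
Why: Zirconium-catalysed methylalumination (Negishi carboalumination) adds Me and Al syn with Al at the terminal carbon, which fixes C20 cis to C2, and the derived alanate opens ethylene oxide with retention, while the free hydroxyl is merely masked as its aluminium alkoxide.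

Step 13
Reactants: 22 diol
Product: 23 dialdehyde (C18 enal and C3 β,γ-unsaturated aldehyde)
Conditions: Dess–Martin periodinane (2.5 equiv), pyridine, CH2Cl2, 0 °C
Reagents that add atoms: none
Why: Buffered Dess–Martin oxidation converts both primary alcohols at once and is mild enough not to move the C10=C1 alkene into conjugation.

Step 14
Reactants: 23 dialdehyde
Product: 24 open-chain silyl dienol ether trienal
Conditions: TESOTf (1.05 equiv), Et3N, CH2Cl2, −78 °C; cold aq NaHCO3; Et3N-deactivated silica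
Reagents that add atoms: triethylsilyl trifluoromethanesulfonate, CC[Si](CC)(CC)OS(=O)(=O)C(F)(F)F
Why: In this soft enolisation with silyl triflate and amine, the C2 hydrogens (α to the C3 carbonyl and also allylic) are removed far faster than the γ-hydrogens of the conjugated C18 enal, so one equivalent at −78 °C should silylate only O3 and leave C10=C1 in place, and because only the 1E enol ether can reach the s-cis conformer, the 1Z isomer is separated and hydrolysed back to 23.

Step 15
Reactants: 24 open-chain silyl dienol ether trienal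
Product: 25 trans-decalin C18 aldehyde with C1=C2 alkene and TES ethers at O3 (axial) and O8 (equatorial)
Conditions: BHT (cat.), toluene (0.005 M), base-washed sealed tube, 140 °C
Reagents that add atoms: none
Why: This is a thermal, concerted but asynchronous [4+2] cycloaddition whose closest known class is the type 1 intramolecular Diels–Alder reaction of 1,7,9-decatrienals: the O3 donor raises the HOMO coefficient at C10 and the formyl group the LUMO coefficient at C5, so the C5–C10 bond runs ahead of C3–C4. Ring B (C5 to C10) closes through the C6–C9 tether folded as a chair, and ring A (C1 to C5 plus C10) is the new cyclohexene, formed with the dienophile stacked under the s-cis diene in a boat-like array. C5 and C10 are set by the formyl-endo, tether-exo orientation, which leaves H5 and C20 on opposite faces (trans fusion). C4 follows from suprafacial addition to the E-enal (CHO stays cis to H5, so C18 is equatorial and C19 axial, syn to C20), and C3 follows from the E-enol ether (OTES stays cis to C9 and to CHO, hence axial, a centre erased in step 19). The step needs facial and endo selectivity: the face is fixed by C9 and C8, whose side chain and OTES group are both equatorial in only one chair fold of the tether, and the endo mode is favoured by secondary overlap of the formyl group and by the matched polarity of the reacting termini. High dilution, a radical inhibitor and acid-free glass are used because the inner C20 methyl retards the reaction and opens a competing 1,5-hydrogen shift.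

Step 16
Reactants: 25 decalin aldehyde
Product: 26 C18 primary alcohol
Conditions: i-Bu2AlH, CH2Cl2, −78 °C
Reagents that add atoms: none
Why: Hydride reduction of the neopentyl aldehyde removes the risk of a later β-keto aldehyde, and at −78 °C the aluminium alkoxide should not trigger silyl migration from O3.

Step 17
Reactants: 26 C18 alcohol
Product: 27 C18 TBS ether
Conditions: TBSOTf, 2,6-lutidine, CH2Cl2, 0 °C
Reagents that add atoms: tert-butyldimethylsilyl trifluoromethanesulfonate, CC(C)(C)[Si](C)(C)OS(=O)(=O)C(F)(F)F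
Why: Silyl triflate silylation overcomes the neopentyl hindrance and gives an ether clearly more robust than TES.

Step 18
Reactants: 27 fully silylated decalin
Product: 28 C3,C8-diol
Conditions: HF·pyridine, pyridine, THF, 0 °C to rt
Reagents that add atoms: none
Why: Buffered fluoride desilylation discriminates by bulk at silicon, so both TES ethers fall while the neopentyl TBS and the two TBDPS ethers remain.

Step 19
Reactants: 28 diol
Product: 29 C1-en-3-one C8-ketone
Conditions: Dess–Martin periodinane, pyridine, CH2Cl2, rt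
Reagents that add atoms: none
Why: Dess–Martin oxidation of the allylic and the saturated secondary alcohol in one operation erases the provisional C3 centre and gives an enone with no enolisable position, since C4 and C10 are quaternary.

Step 20
Reactants: 29 enone ketone
Product: 30 C8(17)-methylene enone
Conditions: Ph3PCH3Br, KOt-Bu, THF, 0 °C; then 29 (1.2 equiv of ylide), −78 to 0 °C
Reagents that add atoms: methyltriphenylphosphonium bromide, C[P+](c1ccccc1)(c1ccccc1)c1ccccc1.[Br-]
Why: Wittig methylenation favours the saturated, less hindered C8 ketone over the conjugated C3 carbonyl shielded by quaternary C4 (the same preference is known for bicyclic enediones), and any enolisation at C9 returns the favoured equatorial side chain.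

Step 21
Reactants: 30 methylene enone
Product: 31 saturated C3 ketone
Conditions: [(Ph3P)CuH]6, H2O, degassed toluene, rt
Reagents that add atoms: none
Why: Copper hydride conjugate reduction delivers hydride to C1 of the enone only and leaves the isolated 1,1-disubstituted and trisubstituted alkenes alone.

Step 22
Reactants: 31 C3 ketone
Product: 33 2-hydroxy-3-ketone (equatorial OH), via potassium enolate 32 (not isolated)
Conditions: KN(SiMe3)2, THF, −78 °C; 2-(phenylsulfonyl)-3-phenyloxaziridine, −78 °C; AcOH quench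
Reagents that add atoms: 2-(phenylsulfonyl)-3-phenyloxaziridine, O=S(=O)(c1ccccc1)N1OC1c1ccccc1
Why: In the Davis enolate hydroxylation only C2 can be deprotonated, the oxidant approaches the face opposite the syn-axial C19 and C20 methyls to give the equatorial (also thermodynamically preferred) C2 alcohol, and unactivated alkenes are inert to the oxaziridine.

Step 23
Reactants: 33 hydroxy ketone
Product: 34 C2 TES ether
Conditions: TESCl, imidazole, DMF, 0 °C to rt
Reagents that add atoms: chlorotriethylsilane, CC[Si](Cl)(CC)CC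
Why: Mild silylation blocks O2 before O3 is created and prevents ketol transposition, with the small TES group chosen to keep the neighbouring C3 site accessible.

Step 24
Reactants: 34 silyloxy ketone
Product: 35 C3 equatorial alcohol
Conditions: NaBH4, MeOH/THF, −20 to 0 °C
Reagents that add atoms: none
Why: In this borohydride reduction of a 4,4-disubstituted 3-ketone, hydride enters along the axial trajectory on the face away from C19 and C20, which gives the equatorial C3 alcohol trans to O2 as in the target.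

Step 25
Reactants: 35 C3 alcohol; 36 angelic acid
Product: 38 fully silylated C3 angelate, via mixed anhydride 37 (not isolated)
Conditions: 36, 2,4,6-Cl3C6H2COCl, Et3N, toluene, rt; then 35, toluene, 80 °C (no DMAP)
Reagents that add atoms: none
Why: Yamaguchi-type mixed-anhydride esterification run without a nucleophilic catalyst acylates at the less hindered angeloyl carbon and avoids the addition–elimination pathway that would turn the Z-ester into the tiglate.

Step 26
Reactants: 38 silylated angelate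
Product: 39 target CNP0324138.1
Conditions: HF·pyridine (excess), THF, 0 °C to rt
Reagents that add atoms: none
Why: Global fluoride desilylation in a mildly acidic medium removes the TES, TBS and both TBDPS groups without the base-induced acyl migration from O3 to O2 or O18 and without touching the alkenes.

Compound list
1 | 2-butyne-1,4-diol | OCC#CCO | starting material
2 | 1,4-bis(tert-butyldiphenylsilyloxy)but-2-yne | CC(C)(C)[Si](c1ccccc1)(c1ccccc1)OCC#CCO[Si](c1ccccc1)(c1ccccc1)C(C)(C)C | intermediate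
3 | (E)-2-(tributylstannyl)but-2-ene-1,4-diol bis-TBDPS ether (H and Sn cis) | CCCC[Sn](CCCC)(CCCC)/C(CO[Si](c1ccccc1)(c1ccccc1)C(C)(C)C)=C/CO[Si](c1ccccc1)(c1ccccc1)C(C)(C)C | intermediate
4 | (E)-2-iodobut-2-ene-1,4-diol bis-TBDPS ether (two CH2O groups cis) | CC(C)(C)[Si](c1ccccc1)(c1ccccc1)OC/C=C(/I)CO[Si](c1ccccc1)(c1ccccc1)C(C)(C)C | intermediate
5 | 4-ethoxy-4-oxobutylzinc bromide | CCOC(=O)CCC[Zn]Br | starting material
6 | ethyl (Z)-7-(tert-butyldiphenylsilyloxy)-5-[(tert-butyldiphenylsilyloxy)methyl]hept-5-enoate | CCOC(=O)CCC/C(=C/CO[Si](c1ccccc1)(c1ccccc1)C(C)(C)C)CO[Si](c1ccccc1)(c1ccccc1)C(C)(C)C | intermediate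
7 | (Z)-7-(tert-butyldiphenylsilyloxy)-5-[(tert-butyldiphenylsilyloxy)methyl]hept-5-enoic acid | OC(=O)CCC/C(=C/CO[Si](c1ccccc1)(c1ccccc1)C(C)(C)C)CO[Si](c1ccccc1)(c1ccccc1)C(C)(C)C | intermediate
8 | (R)-4-benzyl-2-oxazolidinone | O=C1N[C@H](Cc2ccccc2)CO1 | starting material
9 | mixed anhydride of acid 7 and pivalic acid | CC(C)(C)C(=O)OC(=O)CCC/C(=C/CO[Si](c1ccccc1)(c1ccccc1)C(C)(C)C)CO[Si](c1ccccc1)(c1ccccc1)C(C)(C)C | intermediate
10 | (R)-4-benzyl-3-[(Z)-7-(TBDPS-oxy)-5-(TBDPS-oxymethyl)hept-5-enoyl]oxazolidin-2-one | O=C(CCC/C(=C/CO[Si](c3ccccc3)(c3ccccc3)C(C)(C)C)CO[Si](c3ccccc3)(c3ccccc3)C(C)(C)C)N1[C@H](Cc2ccccc2)COC1=O | intermediate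
11 | 4-pentenal | C=CCCC=O | starting material
12 | ethyl (E)-2-methylhepta-2,6-dienoate | C=CCC/C=C(\C)C(=O)OCC | intermediate
13 | ethyl (E)-2-methyl-6-oxohex-2-enoate | O=CCC/C=C(\C)C(=O)OCC | intermediate
14 | dibutylboron (Z)-enolate of imide 10 (O and C11 cis) | CCCCB(CCCC)O/C(=C\CC/C(=C/CO[Si](c3ccccc3)(c3ccccc3)C(C)(C)C)CO[Si](c3ccccc3)(c3ccccc3)C(C)(C)C)N1[C@H](Cc2ccccc2)COC1=O | intermediate
15 | syn-aldol imide: acyl chain with C9 (R, bearing the C11–C16 side chain), C8 (S, OH), then C7, C6 and the (E)-ethyl 2-methylenoate C5=C4(C19)–C18 | CCOC(=O)/C(C)=C/CC[C@H](O)[C@@H](CC/C(=C/CO[Si](c3ccccc3)(c3ccccc3)C(C)(C)C)CO[Si](c3ccccc3)(c3ccccc3)C(C)(C)C)C(=O)N1[C@H](Cc2ccccc2)COC1=O | intermediate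
16 | Weinreb amide of the syn-aldol (C8 OH free) | CCOC(=O)/C(C)=C/CC[C@H](O)[C@@H](CC/C(=C/CO[Si](c3ccccc3)(c3ccccc3)C(C)(C)C)CO[Si](c3ccccc3)(c3ccccc3)C(C)(C)C)C(=O)N(C)OC | intermediate
17 | C8 TES ether of Weinreb amide 16 | CCOC(=O)/C(C)=C/CC[C@H](O[Si](CC)(CC)CC)[C@@H](CC/C(=C/CO[Si](c3ccccc3)(c3ccccc3)C(C)(C)C)CO[Si](c3ccccc3)(c3ccccc3)C(C)(C)C)C(=O)N(C)OC | intermediate
18 | C10 aldehyde with (E)-allylic alcohol at C18 | OC/C(C)=C/CC[C@H](O[Si](CC)(CC)CC)[C@@H](CC/C(=C/CO[Si](c3ccccc3)(c3ccccc3)C(C)(C)C)CO[Si](c3ccccc3)(c3ccccc3)C(C)(C)C)C=O | intermediate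
19 | terminal alkyne (C10≡C1) with free C18 allylic alcohol | OC/C(C)=C/CC[C@H](O[Si](CC)(CC)CC)[C@@H](CC/C(=C/CO[Si](c3ccccc3)(c3ccccc3)C(C)(C)C)CO[Si](c3ccccc3)(c3ccccc3)C(C)(C)C)C#C | intermediate
20 | (E)-vinylalane (Me and Al cis), O18 as dimethylaluminium alkoxide | C[Al](C)OC/C(C)=C/CC[C@H](O[Si](CC)(CC)CC)[C@@H](CC/C(=C/CO[Si](c3ccccc3)(c3ccccc3)C(C)(C)C)CO[Si](c3ccccc3)(c3ccccc3)C(C)(C)C)/C(C)=C/[Al](C)C | intermediate
21 | lithium butyl(dimethyl)vinylalanate derived from 20 | [Li+].C[Al](C)OC/C(C)=C/CC[C@H](O[Si](CC)(CC)CC)[C@@H](CC/C(=C/CO[Si](c3ccccc3)(c3ccccc3)C(C)(C)C)CO[Si](c3ccccc3)(c3ccccc3)C(C)(C)C)/C(C)=C/[Al-](C)(C)CCCC | intermediate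
22 | diol: C3 homoallylic alcohol on the (E)-C10(C20)=C1 alkene and C18 allylic alcohol | OC/C(C)=C/CC[C@H](O[Si](CC)(CC)CC)[C@@H](CC/C(=C/CO[Si](c3ccccc3)(c3ccccc3)C(C)(C)C)CO[Si](c3ccccc3)(c3ccccc3)C(C)(C)C)/C(C)=C/CCO | intermediate
23 | dialdehyde: (E)-2-methylenal (C18) and β,γ-unsaturated aldehyde (C3) | O=C/C(C)=C/CC[C@H](O[Si](CC)(CC)CC)[C@@H](CC/C(=C/CO[Si](c3ccccc3)(c3ccccc3)C(C)(C)C)CO[Si](c3ccccc3)(c3ccccc3)C(C)(C)C)/C(C)=C/CC=O | intermediate
24 | key-step precursor: open-chain trienal with (E)-2-methylenal (C18, C4, C5), C8 OTES, C9 side chain and (1E,3E)-1-triethylsilyloxy-4-methyl diene (C3, C2, C1, C10) | O=C/C(C)=C/CC[C@H](O[Si](CC)(CC)CC)[C@@H](CC/C(=C/CO[Si](c3ccccc3)(c3ccccc3)C(C)(C)C)CO[Si](c3ccccc3)(c3ccccc3)C(C)(C)C)/C(C)=C/C=C/O[Si](CC)(CC)CC | intermediate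
25 | key-step product: trans-decalin, C1=C2 alkene, axial O3-TES, equatorial C18 aldehyde, axial C19 syn to C20, equatorial O8-TES and C9 side chain | CC[Si](CC)(CC)O[C@H]1CC[C@H]2[C@@](C)(C=C[C@H](O[Si](CC)(CC)CC)[C@]2(C)C=O)[C@@H]1CC/C(=C/CO[Si](c3ccccc3)(c3ccccc3)C(C)(C)C)CO[Si](c3ccccc3)(c3ccccc3)C(C)(C)C | intermediate
26 | C18 primary alcohol of 25 | CC[Si](CC)(CC)O[C@H]1CC[C@H]2[C@@](C)(C=C[C@H](O[Si](CC)(CC)CC)[C@]2(C)CO)[C@@H]1CC/C(=C/CO[Si](c3ccccc3)(c3ccccc3)C(C)(C)C)CO[Si](c3ccccc3)(c3ccccc3)C(C)(C)C | intermediate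
27 | C18 TBS ether of 26 | CC[Si](CC)(CC)O[C@H]1CC[C@H]2[C@@](C)(C=C[C@H](O[Si](CC)(CC)CC)[C@]2(C)CO[Si](C)(C)C(C)(C)C)[C@@H]1CC/C(=C/CO[Si](c3ccccc3)(c3ccccc3)C(C)(C)C)CO[Si](c3ccccc3)(c3ccccc3)C(C)(C)C | intermediate
28 | C3 (axial, allylic), C8 (equatorial) diol | O[C@H]1CC[C@H]2[C@@](C)(C=C[C@H](O)[C@]2(C)CO[Si](C)(C)C(C)(C)C)[C@@H]1CC/C(=C/CO[Si](c3ccccc3)(c3ccccc3)C(C)(C)C)CO[Si](c3ccccc3)(c3ccccc3)C(C)(C)C | intermediate
29 | C1-en-3-one, C8 ketone | O=C1CC[C@H]2[C@@](C)(C=CC(=O)[C@]2(C)CO[Si](C)(C)C(C)(C)C)[C@@H]1CC/C(=C/CO[Si](c3ccccc3)(c3ccccc3)C(C)(C)C)CO[Si](c3ccccc3)(c3ccccc3)C(C)(C)C | intermediate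
30 | C8(17)-methylene C1-en-3-one | C=C1CC[C@H]2[C@@](C)(C=CC(=O)[C@]2(C)CO[Si](C)(C)C(C)(C)C)[C@@H]1CC/C(=C/CO[Si](c3ccccc3)(c3ccccc3)C(C)(C)C)CO[Si](c3ccccc3)(c3ccccc3)C(C)(C)C | intermediate
31 | C8(17)-methylene saturated C3 ketone | C=C1CC[C@H]2[C@@](C)(CCC(=O)[C@]2(C)CO[Si](C)(C)C(C)(C)C)[C@@H]1CC/C(=C/CO[Si](c3ccccc3)(c3ccccc3)C(C)(C)C)CO[Si](c3ccccc3)(c3ccccc3)C(C)(C)C | intermediate
32 | potassium C2=C3 enolate of 31 | [K+].C=C1CC[C@H]2[C@@](C)(CC=C([O-])[C@]2(C)CO[Si](C)(C)C(C)(C)C)[C@@H]1CC/C(=C/CO[Si](c3ccccc3)(c3ccccc3)C(C)(C)C)CO[Si](c3ccccc3)(c3ccccc3)C(C)(C)C | intermediate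
33 | 2-hydroxy-3-ketone, OH equatorial | C=C1CC[C@H]2[C@@](C)(C[C@H](O)C(=O)[C@]2(C)CO[Si](C)(C)C(C)(C)C)[C@@H]1CC/C(=C/CO[Si](c3ccccc3)(c3ccccc3)C(C)(C)C)CO[Si](c3ccccc3)(c3ccccc3)C(C)(C)C | intermediate
34 | C2 TES ether of 33 | C=C1CC[C@H]2[C@@](C)(C[C@H](O[Si](CC)(CC)CC)C(=O)[C@]2(C)CO[Si](C)(C)C(C)(C)C)[C@@H]1CC/C(=C/CO[Si](c3ccccc3)(c3ccccc3)C(C)(C)C)CO[Si](c3ccccc3)(c3ccccc3)C(C)(C)C | intermediate
35 | C3 equatorial alcohol, trans to the equatorial O2-TES | C=C1CC[C@H]2[C@@](C)(C[C@H](O[Si](CC)(CC)CC)[C@@H](O)[C@]2(C)CO[Si](C)(C)C(C)(C)C)[C@@H]1CC/C(=C/CO[Si](c3ccccc3)(c3ccccc3)C(C)(C)C)CO[Si](c3ccccc3)(c3ccccc3)C(C)(C)C | intermediate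
36 | angelic acid, (Z)-2-methylbut-2-enoic acid | C/C=C(/C)C(=O)O | starting material
37 | angelic 2,4,6-trichlorobenzoic mixed anhydride | C/C=C(/C)C(=O)OC(=O)c1c(Cl)cc(Cl)cc1Cl | intermediate
38 | C3 angelate with O2-TES, O18-TBS, O15/O16-TBDPS | C=C1CC[C@H]2[C@@](C)(C[C@H](O[Si](CC)(CC)CC)[C@@H](OC(=O)/C(C)=C\C)[C@]2(C)CO[Si](C)(C)C(C)(C)C)[C@@H]1CC/C(=C/CO[Si](c3ccccc3)(c3ccccc3)C(C)(C)C)CO[Si](c3ccccc3)(c3ccccc3)C(C)(C)C | intermediate
39 | CNP0324138.1: ent-labda-8(17),13Z-diene-2,3,15,16,18-pentol 3-angelate (O2, O3, C18 equatorial) | C=C1CC[C@H]2[C@@](C)(C[C@H](O)[C@@H](OC(=O)/C(C)=C\C)[C@]2(C)CO)[C@@H]1CC/C(=C/CO)CO | target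

Total step count: 26. Longest linear sequence: 24 steps (steps 1–5 and 8–26). Steps 6 and 7 form the short branch.

Steps most likely to fail

1. Step 15, the cycloaddition.
What may go wrong: the s-cis conformer of the diene is crowded by the inner C20 methyl, so bond formation between two carbons that both become quaternary may be too slow. It could then be overtaken by the 1,5-hydrogen migration from C20 to C3, by protodesilylation of the enol ether, or by leakage through the exo, cis-fusing orientation.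
Fallback: the same two bonds are built by a radical–polar sequence instead of a pericyclic one, setting out from dialdehyde 23.
- Fe(acac)3 and PhSiH3 in EtOH/1,2-dichloroethane transfer a hydrogen atom to C1 of the C10=C1 alkene.
- The tertiary C10 radical adds 6-exo to C5 of the enal and closes ring B.
- The α-formyl radical is reduced to the enolate, which closes ring A by aldol addition to the C3 aldehyde and gives the β-hydroxy aldehyde F1.
- Allylic strain about C5–C4 should place C18 equatorial, and the C3 configuration is of no consequence. The side-chain alkene, flanked by two bulky silyloxymethyl groups, should accept hydrogen more slowly.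
- NaBH4 gives the diol F2, and TBSCl/imidazole silylates the primary hydroxyl to the mono-TBS ether F3.
- Buffered HF·pyridine removes the O8 TES group to give the diol F4, and Dess–Martin oxidation gives the diketone F5.
- Ph3P=CH2 methylenates the open C8 ketone in preference to the neopentyl C3 ketone. The route is rejoined at ketone 31, and steps 14–21 are no longer needed.

2. Step 14, the dienol silylation.
What may go wrong: the conjugated enal may be silylated in competition, the C10=C1 alkene may drift into conjugation, and kinetic enolisation may run largely towards the 1Z geometry, which cannot reach the reactive conformer.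
Fallback: the order of events is changed so that no enal is present when the enol ether is made, setting out from alkynol 19.
- PivCl/pyridine gives the pivalate F6.
- Methylalumination at low temperature (AlMe3, Cp2ZrCl2, one equivalent of water, −25 °C), alanate formation and ethylene oxide give the homoallylic alcohol F7.
- Dess–Martin oxidation gives the β,γ-unsaturated aldehyde F8.
- An excess of TESOTf/Et3N can now be used, and the geometric isomers are separated at leisure to give the 1E dienol ether F9.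
- i-Bu2AlH at −78 °C removes the pivalate to give the allylic alcohol F10, and neutral MnO2 oxidation rejoins the route at 24.

3. Step 25, the angeloylation.
What may go wrong: acylation of a neopentyl alcohol flanked by a silyl ether may be sluggish, prolonged heating may cause Z-to-E isomerisation of the acyl donor, and the silyl group may migrate from O2 to O3.
Fallback: the Z-alkene is built on the ester instead of being transferred, setting out from alcohol 35.
- 2-[Bis(2,2,2-trifluoroethoxy)phosphoryl]propanoic acid with DCC/DMAP gives the phosphonopropionate F11. No alkene is present at this point, so a nucleophilic catalyst is harmless.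
- Still–Gennari olefination with acetaldehyde (KN(SiMe3)2, 18-crown-6, THF, −78 °C) forms the (Z)-2-methylbut-2-enoate and rejoins the route at 38.

Further compounds
F1 | step 15 | β-hydroxy aldehyde: trans-decalin with saturated ring A, C3 OH (drawn equatorial), equatorial C18 aldehyde, O8-TES | CC[Si](CC)(CC)O[C@H]1CC[C@H]2[C@@](C)(CC[C@@H](O)[C@]2(C)C=O)[C@@H]1CC/C(=C/CO[Si](c3ccccc3)(c3ccccc3)C(C)(C)C)CO[Si](c3ccccc3)(c3ccccc3)C(C)(C)C
F2 | step 15 | C3,C18-diol with O8-TES | CC[Si](CC)(CC)O[C@H]1CC[C@H]2[C@@](C)(CC[C@@H](O)[C@]2(C)CO)[C@@H]1CC/C(=C/CO[Si](c3ccccc3)(c3ccccc3)C(C)(C)C)CO[Si](c3ccccc3)(c3ccccc3)C(C)(C)C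
F3 | step 15 | C18 mono-TBS ether, C3 OH free, O8-TES | CC[Si](CC)(CC)O[C@H]1CC[C@H]2[C@@](C)(CC[C@@H](O)[C@]2(C)CO[Si](C)(C)C(C)(C)C)[C@@H]1CC/C(=C/CO[Si](c3ccccc3)(c3ccccc3)C(C)(C)C)CO[Si](c3ccccc3)(c3ccccc3)C(C)(C)C
F4 | step 15 | saturated C3,C8-diol | O[C@H]1CC[C@H]2[C@@](C)(CC[C@@H](O)[C@]2(C)CO[Si](C)(C)C(C)(C)C)[C@@H]1CC/C(=C/CO[Si](c3ccccc3)(c3ccccc3)C(C)(C)C)CO[Si](c3ccccc3)(c3ccccc3)C(C)(C)C
F5 | step 15 | saturated C3,C8-diketone | O=C1CC[C@H]2[C@@](C)(CCC(=O)[C@]2(C)CO[Si](C)(C)C(C)(C)C)[C@@H]1CC/C(=C/CO[Si](c3ccccc3)(c3ccccc3)C(C)(C)C)CO[Si](c3ccccc3)(c3ccccc3)C(C)(C)C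
F6 | step 14 | C18 pivalate of alkynol 19 | CC(C)(C)C(=O)OC/C(C)=C/CC[C@H](O[Si](CC)(CC)CC)[C@@H](CC/C(=C/CO[Si](c3ccccc3)(c3ccccc3)C(C)(C)C)CO[Si](c3ccccc3)(c3ccccc3)C(C)(C)C)C#C
F7 | step 14 | C3 homoallylic alcohol, C18 pivalate | CC(C)(C)C(=O)OC/C(C)=C/CC[C@H](O[Si](CC)(CC)CC)[C@@H](CC/C(=C/CO[Si](c3ccccc3)(c3ccccc3)C(C)(C)C)CO[Si](c3ccccc3)(c3ccccc3)C(C)(C)C)/C(C)=C/CCO
F8 | step 14 | C3 β,γ-unsaturated aldehyde, C18 pivalate | CC(C)(C)C(=O)OC/C(C)=C/CC[C@H](O[Si](CC)(CC)CC)[C@@H](CC/C(=C/CO[Si](c3ccccc3)(c3ccccc3)C(C)(C)C)CO[Si](c3ccccc3)(c3ccccc3)C(C)(C)C)/C(C)=C/CC=O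
F9 | step 14 | (1E,3E)-TES dienol ether, C18 pivalate | CC(C)(C)C(=O)OC/C(C)=C/CC[C@H](O[Si](CC)(CC)CC)[C@@H](CC/C(=C/CO[Si](c3ccccc3)(c3ccccc3)C(C)(C)C)CO[Si](c3ccccc3)(c3ccccc3)C(C)(C)C)/C(C)=C/C=C/O[Si](CC)(CC)CC
F10 | step 14 | (1E,3E)-TES dienol ether with free C18 allylic alcohol | OC/C(C)=C/CC[C@H](O[Si](CC)(CC)CC)[C@@H](CC/C(=C/CO[Si](c3ccccc3)(c3ccccc3)C(C)(C)C)CO[Si](c3ccccc3)(c3ccccc3)C(C)(C)C)/C(C)=C/C=C/O[Si](CC)(CC)CC
F11 | step 25 | C3 2-[bis(2,2,2-trifluoroethoxy)phosphoryl]propanoate of 35 (epimeric at the phosphonate carbon) | C=C1CC[C@H]2[C@@](C)(C[C@H](O[Si](CC)(CC)CC)[C@@H](OC(=O)C(C)P(=O)(OCC(F)(F)F)OCC(F)(F)F)[C@]2(C)CO[Si](C)(C)C(C)(C)C)[C@@H]1CC/C(=C/CO[Si](c3ccccc3)(c3ccccc3)C(C)(C)C)CO[Si](c3ccccc3)(c3ccccc3)C(C)(C)C
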